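**Plan**

1. Numbering: ring C1 (carbinol), C3 (Cl), C4 (Br, CH3); side chain C1′ (=CH2), C2′, C3′, C4′ (CHOH). Retrosynthetic cuts in order: C3–Cl and C4–Br (back to a C3=C4 alkene), C2′–C3′ (allyl dianion plus isopropenyl oxirane), C1′=CH2 and C1′–CH3 (back to a carboxyl on C1), then ring bond C1–C2 with a C4–O ester bond restored.
2. Enabling feature: C1 is a fully substituted carbinol carbon next to the carboxyl-derived C1′, and C2–C3=C4 is an allyl unit once the halogens are removed. C1–C2 is therefore the bond a [3,3] shift makes from an ester whose oxygen sat on C4, and linking the two halves through C5–C6 makes that ester a 6-methyl-6-vinyl δ-lactone.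
3. Forward: (S)-linalool is cleaved to a lactol, homologated by one carbon, oxidised to the δ-lactone and α-oxygenated. The lactone is a temporary ring, and the only carbocycle arises in the ring-contracting Ireland–Claisen step.
4. The acid is converted into an isopropenyl group, whose methyl is lithiated and joined to (S)-2-isopropenyloxirane. The halogens are added last.
5. Stereochemistry: C1 comes from C3 of linalool, relayed across one face in the Claisen step. C4′ comes from the resolved epoxide. C3 and C4 come from anti addition steered by the C1 hydroxyl (Cl cis, Br trans to OH).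

Key step: step 6

Assumption: (S)-(+)-linalool of high enantiomeric purity is taken as the commercial starting material, and the sense of the epoxide resolution in step 11 is taken from the behaviour of simple terminal epoxides.

**Route**

Step 1
Reactants: 1 (S)-linalool
Product: 3 (5S)-5-ethenyl-5-methyloxolan-2-ol (lactol; anomer mixture), via secondary ozonide 2 (not isolated)
Conditions: O3, CH2Cl2, −78 °C (Sudan Red 7B end point); PPh3, −78 °C to rt
Reagents that add atoms: ozone, [O-][O+]=O
Why: Chemoselective ozonolysis with reductive work-up: ozone attacks the electron-rich trisubstituted alkene far faster than the monosubstituted vinyl group, and the resulting γ-hydroxy aldehyde closes to the lactol with the carbinol center untouched.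

Step 2
Reactants: 3 (5S)-5-ethenyl-5-methyloxolan-2-ol
Product: 4 (3S)-7-methoxy-3-methylhepta-1,6-dien-3-ol (E/Z mixture)
Conditions: MeOCH2PPh3Cl (excess), KOtBu, THF, 0 °C to rt
Reagents that add atoms: (methoxymethyl)triphenylphosphonium chloride, COC[P+](c1ccccc1)(c1ccccc1)c1ccccc1.[Cl-]
Why: Wittig olefination of the lactol through its open hydroxy aldehyde form (excess ylide covers the acidic hydroxyl) adds the one carbon that becomes the lactone carbonyl, and the alkene geometry is of no consequence.

Step 3
Reactants: 4 (3S)-7-methoxy-3-methylhepta-1,6-dien-3-ol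
Product: 6 (6S)-6-ethenyl-6-methyloxan-2-one, via lactol 5 (not isolated)
Conditions: 0.5 M aq HCl, THF, rt; then TEMPO (10 mol %), PhI(OAc)2, CH2Cl2, rt
Reagents that add atoms: water, O
Why: Enol ether hydrolysis gives the homologous aldehyde, which the tertiary hydroxyl traps as the six-membered lactol, and oxoammonium (TEMPO) oxidation converts it into the lactone without a chromium oxidant that could cause oxidative transposition of the tertiary vinyl carbinol.

Step 4
Reactants: 6 (6S)-6-ethenyl-6-methyloxan-2-one
Product: 8 (6S)-6-ethenyl-3-hydroxy-6-methyloxan-2-one (both C3 epimers), via potassium enolate 7 (not isolated)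
Conditions: KN(SiMe3)2, THF, −78 °C; 3-phenyl-2-(phenylsulfonyl)oxaziridine, −78 °C; aq NH4Cl
Reagents that add atoms: 3-phenyl-2-(phenylsulfonyl)oxaziridine, O=S(=O)(c1ccccc1)N1OC1c1ccccc1
Why: Davis oxidation of the lactone enolate places oxygen on C3, and the epimer mixture is irrelevant because C3 becomes trigonal in step 6.

Step 5
Reactants: 8 (6S)-6-ethenyl-3-hydroxy-6-methyloxan-2-one
Product: 9 (6S)-3-{[tert-butyl(dimethyl)silyl]oxy}-6-ethenyl-6-methyloxan-2-one
Conditions: TBSCl, imidazole, DMF, rt
Reagents that add atoms: tert-butyldimethylsilyl chloride, CC(C)(C)[Si](C)(C)Cl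
Why: Standard imidazole-promoted silylation of the secondary α-hydroxyl gives a base-stable ether that the enolate cannot expel.

Step 6
Reactants: 9 (6S)-3-{[tert-butyl(dimethyl)silyl]oxy}-6-ethenyl-6-methyloxan-2-one
Product: 12 (1S)-1-{[tert-butyl(dimethyl)silyl]oxy}-4-methylcyclohex-3-ene-1-carboxylic acid, via ketene silyl acetal 10 (not isolated), via silyl ester 11 (not isolated)
Conditions: LiN(iPr)2, THF, −78 °C; TBSCl, DMPU, −78 °C to rt; toluene, 105 °C; AcOH–THF–H2O, rt
Reagents that add atoms: none
Why: Kinetic deprotonation at C3 and O-silylation give the cyclic ketene silyl acetal 10, whose C3=C2–O1–C6–CH=CH2 array undergoes a concerted [3,3]-sigmatropic shift (Ireland–Claisen rearrangement) that joins C3 to the vinyl terminus and breaks C6–O1, so that silyl ester 11 and, after hydrolysis, acid 12 should result. The closest known reaction type is the ring-contracting Ireland–Claisen rearrangement of 6-alkenyl δ-lactone ketene silyl acetals to cyclohex-3-enecarboxylic acids, here run on a glycolate-type (α-silyloxy) enolate. The cyclohexene closes inside the six-atom pericyclic array itself: because C4–C5 ties the enolate carbon to the allylic carbon, the transition state must be a boat (bicyclo[2.2.2]octane-like), and the oxacycle opens as the carbocycle forms. The one new stereocenter, C1 of 12, is controlled by C6 of the lactone, since the vinyl group can reach the enolate only across its own face of the ring, suprafacially on both partners, so that (6S) gives (1S), while the C3 epimers of 9 converge once C3 is trigonal. The step needs O- rather than C-silylation and the [3,3] shift rather than thermal loss of the tertiary allylic carboxylate; trapping with TBSCl/DMPU at −78 °C, an α-silyloxy enolate without a β-leaving group, and the gain of a silyl ester C=O from the ketene acetal are expected to secure both.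

Step 7
Reactants: 12 (1S)-1-{[tert-butyl(dimethyl)silyl]oxy}-4-methylcyclohex-3-ene-1-carboxylic acid
Product: 14 1-[(1S)-1-{[tert-butyl(dimethyl)silyl]oxy}-4-methylcyclohex-3-en-1-yl]ethan-1-one, via dilithium diolate 13 (not isolated)
Conditions: MeLi (2.5 equiv), Et2O, 0 °C to rt; inverse quench into cold 1 M aq HCl
Reagents that add atoms: methyllithium, [Li]C
Why: Ketone synthesis from a carboxylic acid and an organolithium: addition to the lithium carboxylate stops at the dilithium 1,1-diolate, which releases the methyl ketone only on acidic quench, and the quaternary α-carbon further disfavours over-addition.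

Step 8
Reactants: 14 1-[(1S)-1-{[tert-butyl(dimethyl)silyl]oxy}-4-methylcyclohex-3-en-1-yl]ethan-1-one
Product: 15 tert-butyl(dimethyl){[(1S)-4-methyl-1-(prop-1-en-2-yl)cyclohex-3-en-1-yl]oxy}silane
Conditions: Ph3PCH3Br, KOtBu, toluene, 80 °C
Reagents that add atoms: methyltriphenylphosphonium bromide, C[P+](c1ccccc1)(c1ccccc1)c1ccccc1.[Br-]
Why: Wittig methylenation under the potassium tert-butoxide, elevated-temperature conditions used for hindered ketones turns the acetyl group into the isopropenyl group without touching C1.

Step 9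
Reactants: 15 tert-butyl(dimethyl){[(1S)-4-methyl-1-(prop-1-en-2-yl)cyclohex-3-en-1-yl]oxy}silane
Product: 16 (1S)-4-methyl-1-(prop-1-en-2-yl)cyclohex-3-en-1-ol
Conditions: Bu4NF, THF, 50 °C
Reagents that add atoms: none
Why: Fluoride-induced cleavage of the hindered tertiary silyl ether frees the hydroxyl whose alkoxide directs the metalation in step 12.

Step 10
Reactants: 17 methacrolein; 18 trimethylsulfonium iodide
Product: 19 rac-2-(prop-1-en-2-yl)oxirane
Conditions: KOtBu, DMSO–THF, 0 °C to rt; distillation
Reagents that add atoms: none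
Why: Corey–Chaykovsky epoxidation: dimethylsulfonium methylide adds 1,2 to the enal and closes to the alkenyl oxirane, in contrast to the conjugate addition shown by sulfoxonium ylides.

Step 11
Reactants: 19 rac-2-(prop-1-en-2-yl)oxirane
Product: 20 (2S)-2-(prop-1-en-2-yl)oxirane
Conditions: (S,S)-N,N′-bis(3,5-di-tert-butylsalicylidene)-1,2-cyclohexanediaminocobalt acetate [(S,S)-(salen)Co(OAc), trivalent cobalt] (0.5 mol %), H2O (0.55 equiv), neat, 0 °C to rt; distillation
Reagents that add atoms: none
Why: Jacobsen hydrolytic kinetic resolution: the cobalt catalyst hydrates one enantiomer of the terminal epoxide at its CH2 terminus much faster than the other, and the volatile unreacted epoxide is distilled from the diol; by analogy with propylene oxide and butadiene monoepoxide the (S,S)-catalyst is expected to leave the (S)-epoxide, and the antipodal catalyst is used should the sense prove opposite.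

Step 12
Reactants: 16 (1S)-4-methyl-1-(prop-1-en-2-yl)cyclohex-3-en-1-ol; 20 (2S)-2-(prop-1-en-2-yl)oxirane
Product: 22 (3R)-6-[(1S)-1-hydroxy-4-methylcyclohex-3-en-1-yl]-2-methylhepta-1,6-dien-3-ol, via dilithio dianion 21 (not isolated)
Conditions: n-BuLi (2.2 equiv), TMEDA, hexane–Et2O, 0 °C to rt; 20, THF, −78 to 0 °C; aq NH4Cl
Reagents that add atoms: none
Why: Alkoxide-directed allylic lithiation gives a 2-substituted allyl dianion whose two CH2 termini are equivalent, and SN2 opening of the epoxide at its unsubstituted carbon forms C2′–C3′ while the carbinol center of 20 is carried over unchanged as (R)-C4′.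

Step 13
Reactants: 22 (3R)-6-[(1S)-1-hydroxy-4-methylcyclohex-3-en-1-yl]-2-methylhepta-1,6-dien-3-ol
Product: 23 (1S)-1-[(5R)-5-{[tert-butyl(dimethyl)silyl]oxy}-6-methylhepta-1,6-dien-2-yl]-4-methylcyclohex-3-en-1-ol
Conditions: TBSCl, imidazole, DMF, 0 °C to rt
Reagents that add atoms: tert-butyldimethylsilyl chloride, CC(C)(C)[Si](C)(C)Cl
Why: Selective silylation of the secondary allylic hydroxyl (the tertiary one does not react under these conditions) leaves the ring hydroxyl as the only group able to bind titanium in step 14.

Step 14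
Reactants: 23 (1S)-1-[(5R)-5-{[tert-butyl(dimethyl)silyl]oxy}-6-methylhepta-1,6-dien-2-yl]-4-methylcyclohex-3-en-1-ol
Product: 25 (1S,3S,4S)-4-bromo-1-[(5R)-5-{[tert-butyl(dimethyl)silyl]oxy}-6-methylhepta-1,6-dien-2-yl]-3-chloro-4-methylcyclohexan-1-ol, via titanium alkoxide 24 (not isolated)
Conditions: ClTi(OiPr)3, hexanes–CH2Cl2, rt; NBS, −20 °C, dark; aq NaHCO3
Reagents that add atoms: N-bromosuccinimide, O=C1CCC(=O)N1Br; chlorotitanium triisopropoxide, CC(C)O[Ti](Cl)(OC(C)C)OC(C)C
Why: Hydroxyl-directed titanium-mediated bromochlorination (known for allylic and homoallylic alcohols): NBS should form the bromonium ion on the face of the trisubstituted C3=C4 alkene opposite the axial C1–O–Ti group, and the titanium-bound chloride is delivered to the proximal carbon C3 through a six-membered array in the trans-diaxial (Fürst–Plattner) sense, placing Cl on C3 cis to the hydroxyl and Br on tertiary C4 trans to it (3S,4S), against the Markovnikov preference of free chloride.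

Step 15
Reactants: 25 (1S,3S,4S)-4-bromo-1-[(5R)-5-{[tert-butyl(dimethyl)silyl]oxy}-6-methylhepta-1,6-dien-2-yl]-3-chloro-4-methylcyclohexan-1-ol
Product: 26 (1S,3S,4S)-4-bromo-3-chloro-1-[(5R)-5-hydroxy-6-methylhepta-1,6-dien-2-yl]-4-methylcyclohexan-1-ol
Conditions: HF·pyridine, pyridine, THF, 0 °C to rt
Reagents that add atoms: none
Why: Acidic fluoride desilylation removes the secondary silyl ether without base, so the tertiary bromide and the secondary chloride are not exposed to elimination.

**Compound list**

1 | (S)-linalool, (3S)-3,7-dimethylocta-1,6-dien-3-ol | C=C[C@@](C)(O)CCC=C(C)C | starting material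
2 | 3-[(3S)-3-hydroxy-3-methylpent-4-en-1-yl]-5,5-dimethyl-1,2,4-trioxolane (secondary ozonide) | C=C[C@@](C)(O)CCC1OOC(C)(C)O1 | intermediate
3 | (5S)-5-ethenyl-5-methyloxolan-2-ol (anomer mixture) | C=C[C@]1(C)CCC(O)O1 | intermediate
4 | (3S)-7-methoxy-3-methylhepta-1,6-dien-3-ol (E/Z mixture) | C=C[C@@](C)(O)CCC=COC | intermediate
5 | (6S)-6-ethenyl-6-methyloxan-2-ol (anomer mixture) | C=C[C@]1(C)CCCC(O)O1 | intermediate
6 | (6S)-6-ethenyl-6-methyloxan-2-one | C=C[C@]1(C)CCCC(=O)O1 | intermediate
7 | potassium (2S)-2-ethenyl-2-methyl-3,4-dihydro-2H-pyran-6-olate (enolate of 6) | C=C[C@]1(C)CCC=C([O-])O1.[K+] | intermediate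
8 | (6S)-6-ethenyl-3-hydroxy-6-methyloxan-2-one (both C3 epimers) | C=C[C@]1(C)CCC(O)C(=O)O1 | intermediate
9 | (6S)-3-{[tert-butyl(dimethyl)silyl]oxy}-6-ethenyl-6-methyloxan-2-one (both C3 epimers) | C=C[C@]1(C)CCC(O[Si](C)(C)C(C)(C)C)C(=O)O1 | intermediate
10 | (2S)-5,6-bis{[tert-butyl(dimethyl)silyl]oxy}-2-ethenyl-2-methyl-3,4-dihydro-2H-pyran | C=C[C@]1(C)CCC(O[Si](C)(C)C(C)(C)C)=C(O[Si](C)(C)C(C)(C)C)O1 | intermediate
11 | tert-butyl(dimethyl)silyl (1S)-1-{[tert-butyl(dimethyl)silyl]oxy}-4-methylcyclohex-3-ene-1-carboxylate | CC(C)(C)[Si](C)(C)OC(=O)[C@]1(O[Si](C)(C)C(C)(C)C)CCC(C)=CC1 | intermediate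
12 | (1S)-1-{[tert-butyl(dimethyl)silyl]oxy}-4-methylcyclohex-3-ene-1-carboxylic acid | OC(=O)[C@]1(O[Si](C)(C)C(C)(C)C)CCC(C)=CC1 | intermediate
13 | dilithium 1-[(1S)-1-{[tert-butyl(dimethyl)silyl]oxy}-4-methylcyclohex-3-en-1-yl]ethane-1,1-diolate | CC(O[Li])(O[Li])[C@]1(O[Si](C)(C)C(C)(C)C)CCC(C)=CC1 | intermediate
14 | 1-[(1S)-1-{[tert-butyl(dimethyl)silyl]oxy}-4-methylcyclohex-3-en-1-yl]ethan-1-one | CC(=O)[C@]1(O[Si](C)(C)C(C)(C)C)CCC(C)=CC1 | intermediate
15 | tert-butyl(dimethyl){[(1S)-4-methyl-1-(prop-1-en-2-yl)cyclohex-3-en-1-yl]oxy}silane | C=C(C)[C@]1(O[Si](C)(C)C(C)(C)C)CCC(C)=CC1 | intermediate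
16 | (1S)-4-methyl-1-(prop-1-en-2-yl)cyclohex-3-en-1-ol | C=C(C)[C@]1(O)CCC(C)=CC1 | intermediate
17 | methacrolein, 2-methylprop-2-enal | C=C(C)C=O | starting material
18 | trimethylsulfonium iodide | C[S+](C)C.[I-] | starting material
19 | rac-2-(prop-1-en-2-yl)oxirane | C=C(C)C1CO1 | intermediate
20 | (2S)-2-(prop-1-en-2-yl)oxirane | C=C(C)[C@H]1CO1 | intermediate
21 | O,C-dilithio derivative of 16 (lithium alkoxide and 2-substituted allyllithium) | [Li]CC(=C)[C@]1(O[Li])CCC(C)=CC1 | intermediate
22 | (3R)-6-[(1S)-1-hydroxy-4-methylcyclohex-3-en-1-yl]-2-methylhepta-1,6-dien-3-ol | C=C(C)[C@H](O)CCC(=C)[C@]1(O)CCC(C)=CC1 | intermediate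
23 | (1S)-1-[(5R)-5-{[tert-butyl(dimethyl)silyl]oxy}-6-methylhepta-1,6-dien-2-yl]-4-methylcyclohex-3-en-1-ol | C=C(C)[C@H](O[Si](C)(C)C(C)(C)C)CCC(=C)[C@]1(O)CCC(C)=CC1 | intermediate
24 | chlorodiisopropoxytitanium alkoxide of 23 (Ti on the ring oxygen) | C=C(C)[C@H](O[Si](C)(C)C(C)(C)C)CCC(=C)[C@]1(O[Ti](Cl)(OC(C)C)OC(C)C)CCC(C)=CC1 | intermediate
25 | (1S,3S,4S)-4-bromo-1-[(5R)-5-{[tert-butyl(dimethyl)silyl]oxy}-6-methylhepta-1,6-dien-2-yl]-3-chloro-4-methylcyclohexan-1-ol | C=C(C)[C@H](O[Si](C)(C)C(C)(C)C)CCC(=C)[C@]1(O)CC[C@](C)(Br)[C@@H](Cl)C1 | intermediate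
26 | (1S,3S,4S)-4-bromo-3-chloro-1-[(5R)-5-hydroxy-6-methylhepta-1,6-dien-2-yl]-4-methylcyclohexan-1-ol | C=C(C)[C@H](O)CCC(=C)[C@]1(O)CC[C@](C)(Br)[C@@H](Cl)C1 | target

**Step count**

Total: 15 steps. Longest linear sequence: 13 steps from (S)-linalool (steps 1–9 and 12–15); steps 10 and 11 supply the epoxide.

**Steps most likely to fail**

Step 14. Three processes could divert the halogenation:
- chloride may open the bromonium ion at tertiary C4 (Markovnikov) instead of C3;
- the titanium alkoxide may direct halogenation to the allylic C1′=CH2 alkene instead of the ring alkene;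
- the C1 oxygen may attack the bromonium ion across the ring (bromoetherification).

The fallback sets out from 23 and comes back at 25, placing the two heteroatoms in separate trans-diaxial openings. Buffered peracid epoxidation (mCPBA, NaHCO3, CH2Cl2, 0 °C) is selective for the trisubstituted ring alkene and is steered to the hydroxyl face by hydrogen bonding, which should give the cis-epoxy alcohol F1. MgBr2·OEt2 should open it at the tertiary carbon from the opposite face to give the bromohydrin F2, with bromine on C4 trans to the C1 hydroxyl. Mesylation of the secondary hydroxyl (MsCl, Et3N, −20 °C) gives the mesylate F3. LiCl in DMF should then replace the mesylate with retention through participation of the neighbouring bromine, the transient bromonium ion being opened axially at C3, which gives 25.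

Step 12. Lithiation may occur at ring allylic positions instead of the isopropenyl methyl group, and the alkenyl epoxide may be opened at its allylic carbon or in the SN2′ sense instead of at the CH2 terminus. The fallback sets out from 16 (through dianion 21) and comes back at 22, and it no longer needs steps 10 and 11. Dianion 21 is alkylated with oxirane (ethylene oxide), which has no regiochemical choice, to give the primary alcohol F4. TEMPO/PhI(OAc)2 oxidises only the primary hydroxyl to the aldehyde F5. Catalytic enantioselective addition of an isopropenylzinc reagent (from 2-bromopropene, t-BuLi and ZnBr2; amino alcohol ligand 3-exo-morpholinoisoborneol, antipode chosen for the (R)-carbinol; one extra equivalent for the free tertiary hydroxyl) then sets C4′ by catalyst control and returns 22.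

Step 6. The [3,3] shift through the strained boat, with a fully substituted silyloxy-bearing terminus, may be slow. Thermal loss of the tertiary allylic carboxylate or C-silylation of the enolate could then take over. The fallback sets out from 8 and comes back at 16; it drops the bulky silyl ether and also removes steps 5 and 9. Hydroxy lactone 8 is treated with Me3SiCl/Et3N and then LiN(iPr)2/Me3SiCl at −78 °C to give the bis(trimethylsilyl) ketene acetal F6, the dianion-type variant of the ester enolate Claisen rearrangement known for allyl esters of α-hydroxy acids. Heating should give the rearranged silyl ester F7, and aqueous acid the hydroxy acid F8. Excess methyllithium gives the hydroxy ketone F9, and Wittig methylenation with excess ylide returns 16.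

**Further compounds**

F1 | step 14 | 3,4-epoxide of 23 with the oxirane oxygen cis to the C1 hydroxyl | C=C(C)[C@H](O[Si](C)(C)C(C)(C)C)CCC(=C)[C@]1(O)CC[C@@]2(C)O[C@H]2C1
F2 | step 14 | 4-bromo-3-hydroxy analogue of 25 (3-OH cis and 4-Br trans to the C1 hydroxyl) | C=C(C)[C@H](O[Si](C)(C)C(C)(C)C)CCC(=C)[C@]1(O)CC[C@](C)(Br)[C@@H](O)C1
F3 | step 14 | 3-O-methanesulfonate of F2 | C=C(C)[C@H](O[Si](C)(C)C(C)(C)C)CCC(=C)[C@]1(O)CC[C@](C)(Br)[C@@H](OS(C)(=O)=O)C1
F4 | step 12 | (1S)-1-(5-hydroxypent-1-en-2-yl)-4-methylcyclohex-3-en-1-ol | C=C(CCCO)[C@]1(O)CCC(C)=CC1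
F5 | step 12 | 4-[(1S)-1-hydroxy-4-methylcyclohex-3-en-1-yl]pent-4-enal | C=C(CCC=O)[C@]1(O)CCC(C)=CC1
F6 | step 6 | (2S)-2-ethenyl-2-methyl-5,6-bis[(trimethylsilyl)oxy]-3,4-dihydro-2H-pyran | C=C[C@]1(C)CCC(O[Si](C)(C)C)=C(O[Si](C)(C)C)O1
F7 | step 6 | trimethylsilyl (1S)-4-methyl-1-[(trimethylsilyl)oxy]cyclohex-3-ene-1-carboxylate | C[Si](C)(C)OC(=O)[C@]1(O[Si](C)(C)C)CCC(C)=CC1
F8 | step 6 | (1S)-1-hydroxy-4-methylcyclohex-3-ene-1-carboxylic acid | OC(=O)[C@]1(O)CCC(C)=CC1
F9 | step 6 | 1-[(1S)-1-hydroxy-4-methylcyclohex-3-en-1-yl]ethan-1-one | CC(=O)[C@]1(O)CCC(C)=CC1
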